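**Plan**
- Retrosynthesis: the three MOM ethers come off last and the C4 ketone goes back to a C4 methyl ether. Ring C is then cut at O1–C2 and C3–C4, the acetal carbon (C4) at C4a–C4, and the side chain at the C6–chain C1 bond.
- Enabling feature: ring C (O1, C2, C3, C4, C4a, C8a) holds C2–C3 as the vinyl carbons of a para-oxygenated styrene, set between the phenol oxygen O1 and the oxygen-bearing benzylic C4. It therefore unfolds into the 1-oxadiene O1=C8a–C4a=C4 of an ortho-quinone methide on ring A plus that styrene.
- Forward order: ring A (phloroglucinol) is desymmetrised, the chain is joined at the carbon between the two MOM ethers, C4 is added by ortho-formylation, ring C is closed by the [4+2] step, then C4 is oxidised and the phenols are freed.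
- Stereochemistry: the chain stereocentre is bought with (S)-citronellal and never touched; the E alkene comes from the dehydration; C2 (S) is set by the chiral acid in the cycloaddition.

Key step: step 10

Remark: the hand of the chiral acid that gives (2S) cannot be derived with confidence for this substrate class; that hand is fixed in a pilot run, and the route is written for it.
Remark: ring atoms carry flavanone numbering throughout; chain carbons are counted from the ring (chain C1 to C8).

**Route**

Step 1
Reactants: 1 4-acetoxystyrene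
Product: 2 4-vinylphenol
Conditions: K2CO3 (10 mol%), MeOH, 0 °C → rt; aq. NH4Cl; used at once
Reagents that add atoms: none
Why: base-catalysed transesterification of an aryl acetate is fast in methanol and leaves the vinyl group alone; immediate use avoids polymerisation of the vinylphenol.

Step 2
Reactants: 2 4-vinylphenol
Product: 3 4-(methoxymethoxy)styrene
Conditions: MOMCl, i-Pr2NEt, CH2Cl2, 0 °C → rt
Reagents that add atoms: chloromethyl methyl ether, COCCl
Why: O-alkylation of a phenol with an α-chloro ether (MOM ether formation) is routine and keeps the para oxygen a strong donor for the later cycloaddition.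

Step 3
Reactants: 4 phloroglucinol
Product: 5 3,5-bis(methoxymethoxy)phenol
Conditions: MOMCl (2 equiv), i-Pr2NEt, DMF, 0 °C → rt; chromatography
Reagents that add atoms: chloromethyl methyl ether, COCCl
Why: statistical double MOM etherification of the symmetric triol; the bis-ether should be separable from mono- and tris-ether, which can be recycled.

Step 4
Reactants: 5 3,5-bis(methoxymethoxy)phenol
Product: 6 [3,5-bis(methoxymethoxy)phenoxy]triisopropylsilane
Conditions: i-Pr3SiCl, imidazole, DMF, rt
Reagents that add atoms: chlorotriisopropylsilane, CC(C)[Si](Cl)(C(C)C)C(C)C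
Why: silylation of the remaining phenol gives a bulky ether that neither directs nor tolerates metalation next to it, leaving the carbon between the MOM ethers as the only acidic site.

Step 5
Reactants: 6 [3,5-bis(methoxymethoxy)phenoxy]triisopropylsilane; 7 (S)-citronellal
Product: 9 (3S)-1-[2,6-bis(methoxymethoxy)-4-(triisopropylsilyloxy)phenyl]-3,7-dimethyloct-6-en-1-ol (both C1 epimers), via aryllithium 8 (not isolated)
Conditions: n-BuLi, THF, 0 °C; then 7, −78 °C → 0 °C; aq. NH4Cl
Reagents that add atoms: none
Why: directed ortho-metalation places lithium between the two chelating MOM ethers, and 1,2-addition to the aldehyde at −78 °C should outrun enolisation; the carbinol centre forms unselectively but is removed in step 6, and chain C3 is not involved.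

Step 6
Reactants: 9 (3S)-1-[2,6-bis(methoxymethoxy)-4-(triisopropylsilyloxy)phenyl]-3,7-dimethyloct-6-en-1-ol
Product: 10 {4-[(1E,3S)-3,7-dimethylocta-1,6-dien-1-yl]-3,5-bis(methoxymethoxy)phenoxy}triisopropylsilane
Conditions: Burgess reagent (MeO2CN–SO2NEt3 inner salt), toluene, 50 °C
Reagents that add atoms: none
Why: Burgess dehydration (syn elimination under neutral conditions) of a secondary benzylic alcohol should give the conjugated E alkene from either epimer, without acid that would endanger the MOM ethers or the trisubstituted alkene.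

Step 7
Reactants: 10 {4-[(1E,3S)-3,7-dimethylocta-1,6-dien-1-yl]-3,5-bis(methoxymethoxy)phenoxy}triisopropylsilane
Product: 11 4-[(1E,3S)-3,7-dimethylocta-1,6-dien-1-yl]-3,5-bis(methoxymethoxy)phenol
Conditions: Bu4NF, THF, 0 °C; aq. NH4Cl
Reagents that add atoms: none
Why: fluoride-induced cleavage of an aryl silyl ether is selective; MOM ethers and both alkenes are inert to it.

Step 8
Reactants: 11 4-[(1E,3S)-3,7-dimethylocta-1,6-dien-1-yl]-3,5-bis(methoxymethoxy)phenol
Product: 13 3-[(1E,3S)-3,7-dimethylocta-1,6-dien-1-yl]-6-hydroxy-2,4-bis(methoxymethoxy)benzaldehyde, via hydroxymethyl phenol 12 (not isolated)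
Conditions: MgCl2, Et3N, (CH2O)n, MeCN, 80 °C; cold aq. citric acid
Reagents that add atoms: paraformaldehyde (as formaldehyde), C=O
Why: Casnati–Skattebøl ortho-formylation: the magnesium phenoxide delivers formaldehyde only ortho, and a second formaldehyde oxidises the hydroxymethyl intermediate by hydride transfer; the two ortho positions are equivalent and para is blocked, so a single aldehyde is expected.

Step 9
Reactants: 13 3-[(1E,3S)-3,7-dimethylocta-1,6-dien-1-yl]-6-hydroxy-2,4-bis(methoxymethoxy)benzaldehyde
Product: 14 2-(dimethoxymethyl)-4-[(1E,3S)-3,7-dimethylocta-1,6-dien-1-yl]-3,5-bis(methoxymethoxy)phenol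
Conditions: HC(OMe)3, MeOH, pyridinium p-toluenesulfonate (5 mol%), rt → 40 °C; Et3N, filtration through basic alumina, evaporation; used within hours
Reagents that add atoms: trimethyl orthoformate, COC(OC)OC; methanol, CO
Why: acid-catalysed acetalisation driven by the orthoester as water scavenger; the weak pyridinium acid spares MOM ethers and alkenes, and the large excess of methanol keeps any ionised material capped as the acetal.

Step 10
Reactants: 14 2-(dimethoxymethyl)-4-[(1E,3S)-3,7-dimethylocta-1,6-dien-1-yl]-3,5-bis(methoxymethoxy)phenol; 3 4-(methoxymethoxy)styrene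
Product: 16 (2S)-6-[(1E,3S)-3,7-dimethylocta-1,6-dien-1-yl]-4-methoxy-5,7-bis(methoxymethoxy)-2-[4-(methoxymethoxy)phenyl]chromane (both C4 epimers), via ortho-quinone methide 15 (not isolated)
Conditions: 3 (4 equiv), 3,3'-bis(2,4,6-triisopropylphenyl)-1,1'-binaphthyl-2,2'-diyl hydrogen phosphate (10 mol%, one enantiomer, chosen for the 2S product), 5 Å MS, toluene, −20 → 0 °C, slow addition of 14
Reagents that add atoms: none
Why: Proposed new method: the chiral acid protonates an acetal oxygen of 14, methanol leaves, and the resulting ortho-hydroxyaryl oxocarbenium (the protonated form of methide 15), ion-paired and hydrogen-bonded to the chiral phosphate, is attacked at C4 by the CH2 terminus of 3 (C3–C4) while the phenol oxygen closes onto the developing para-alkoxybenzylic cation (O1–C2) in a concerted but asynchronous inverse-electron-demand hetero-Diels–Alder reaction. The closest known reactions are the achiral acid-catalysed coupling of salicylaldehyde acetals with styrenes to 4-alkoxy-2-arylchromans and the chiral phosphoric acid or N-triflylphosphoramide-catalysed cycloadditions of ortho-quinone methides from ortho-hydroxybenzyl alcohols with styrenes; an enantioselective reaction of a 4-alkoxy methide with a simple styrene is the extension. Ring C closes as a six-membered ring in [4+2] mode from the oxadiene O1=C8a–C4a=C4 and the alkene C2=C3, the second bond forming as a 6-exo-type capture of the cation by oxygen. C2 is controlled by the catalyst: the phosphate is anchored on the phenol O–H, its 3,3'-aryl groups leave one quadrant open for the styrene, and the endo placement of the styrene aryl ties the C2 configuration to that approach; C4 needs no control because it becomes the carbonyl carbon. The step needs regio- and chemoselectivity: the only free phenol lies next to the unsubstituted ring carbon (the later C8), so closure can give only the 6-alkenyl flavan, and the terminal electron-rich styrene, in excess and with 14 kept dilute, should outcompete the hindered internal alkenes of the chain and the nucleophilic C8–H of ring A for the cation.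

Step 11
Reactants: 16 (2S)-6-[(1E,3S)-3,7-dimethylocta-1,6-dien-1-yl]-4-methoxy-5,7-bis(methoxymethoxy)-2-[4-(methoxymethoxy)phenyl]chromane
Product: 17 (2S)-6-[(1E,3S)-3,7-dimethylocta-1,6-dien-1-yl]-5,7-bis(methoxymethoxy)-2-[4-(methoxymethoxy)phenyl]chroman-4-ol (both C4 epimers)
Conditions: pyridinium p-toluenesulfonate (20 mol%), THF/H2O 4:1, 40 °C
Reagents that add atoms: water, O
Why: SN1 solvolysis of a benzylic methyl ether whose cation is stabilised by the three oxygens of ring A proceeds under acid far too weak to cleave MOM ethers or to open the ring at C2.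

Step 12
Reactants: 17 (2S)-6-[(1E,3S)-3,7-dimethylocta-1,6-dien-1-yl]-5,7-bis(methoxymethoxy)-2-[4-(methoxymethoxy)phenyl]chroman-4-ol
Product: 18 (2S)-6-[(1E,3S)-3,7-dimethylocta-1,6-dien-1-yl]-5,7-bis(methoxymethoxy)-2-[4-(methoxymethoxy)phenyl]chroman-4-one
Conditions: Dess–Martin periodinane, pyridine, CH2Cl2, 0 °C → rt
Reagents that add atoms: none
Why: Dess–Martin oxidation of a secondary benzylic alcohol converges both C4 epimers on one ketone; the buffered, non-basic medium avoids retro-oxa-Michael opening at C2 and does not touch the alkenes.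

Step 13
Reactants: 18 (2S)-6-[(1E,3S)-3,7-dimethylocta-1,6-dien-1-yl]-5,7-bis(methoxymethoxy)-2-[4-(methoxymethoxy)phenyl]chroman-4-one
Product: 19 (2S)-6-[(1E,3S)-3,7-dimethylocta-1,6-dien-1-yl]-5,7-dihydroxy-2-(4-hydroxyphenyl)chroman-4-one
Conditions: HCl (3 M aq.)/MeOH 1:9, 35 °C, stopped at full conversion
Reagents that add atoms: none
Why: acid-catalysed transacetalisation of aryl MOM ethers to methanol is the standard deprotection for prenylated flavanones; C2 of a flavanone is configurationally stable in dilute acid, and the mild temperature is chosen to spare the two alkenes.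

**Compound list**
1 | 4-acetoxystyrene | CC(=O)Oc1ccc(C=C)cc1 | starting material
2 | 4-vinylphenol | C=Cc1ccc(O)cc1 | intermediate
3 | 4-(methoxymethoxy)styrene | C=Cc1ccc(OCOC)cc1 | intermediate
4 | phloroglucinol | Oc1cc(O)cc(O)c1 | starting material
5 | 3,5-bis(methoxymethoxy)phenol | COCOc1cc(O)cc(OCOC)c1 | intermediate
6 | [3,5-bis(methoxymethoxy)phenoxy]triisopropylsilane | COCOc1cc(O[Si](C(C)C)(C(C)C)C(C)C)cc(OCOC)c1 | intermediate
7 | (S)-citronellal | CC(C)=CCC[C@H](C)CC=O | starting material
8 | [2,6-bis(methoxymethoxy)-4-(triisopropylsilyloxy)phenyl]lithium | [Li]c1c(OCOC)cc(O[Si](C(C)C)(C(C)C)C(C)C)cc1OCOC | intermediate (not isolated)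
9 | (3S)-1-[2,6-bis(methoxymethoxy)-4-(triisopropylsilyloxy)phenyl]-3,7-dimethyloct-6-en-1-ol (C1 epimers) | CC(C)=CCC[C@H](C)CC(O)c1c(OCOC)cc(O[Si](C(C)C)(C(C)C)C(C)C)cc1OCOC | intermediate
10 | {4-[(1E,3S)-3,7-dimethylocta-1,6-dien-1-yl]-3,5-bis(methoxymethoxy)phenoxy}triisopropylsilane | CC(C)=CCC[C@H](C)/C=C/c1c(OCOC)cc(O[Si](C(C)C)(C(C)C)C(C)C)cc1OCOC | intermediate
11 | 4-[(1E,3S)-3,7-dimethylocta-1,6-dien-1-yl]-3,5-bis(methoxymethoxy)phenol | CC(C)=CCC[C@H](C)/C=C/c1c(OCOC)cc(O)cc1OCOC | intermediate
12 | 4-[(1E,3S)-3,7-dimethylocta-1,6-dien-1-yl]-2-(hydroxymethyl)-3,5-bis(methoxymethoxy)phenol (present as its magnesium phenoxide) | CC(C)=CCC[C@H](C)/C=C/c1c(OCOC)cc(O)c(CO)c1OCOC | intermediate (not isolated)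
13 | 3-[(1E,3S)-3,7-dimethylocta-1,6-dien-1-yl]-6-hydroxy-2,4-bis(methoxymethoxy)benzaldehyde | CC(C)=CCC[C@H](C)/C=C/c1c(OCOC)cc(O)c(C=O)c1OCOC | intermediate
14 | 2-(dimethoxymethyl)-4-[(1E,3S)-3,7-dimethylocta-1,6-dien-1-yl]-3,5-bis(methoxymethoxy)phenol | CC(C)=CCC[C@H](C)/C=C/c1c(OCOC)cc(O)c(c1OCOC)C(OC)OC | intermediate
15 | 4-[(1E,3S)-3,7-dimethylocta-1,6-dien-1-yl]-6-(methoxymethylidene)-3,5-bis(methoxymethoxy)cyclohexa-2,4-dien-1-one (4-methoxy ortho-quinone methide) | CC(C)=CCC[C@H](C)/C=C/C1=C(OCOC)C(=COC)C(=O)C=C1OCOC | intermediate (not isolated)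
16 | (2S)-6-[(1E,3S)-3,7-dimethylocta-1,6-dien-1-yl]-4-methoxy-5,7-bis(methoxymethoxy)-2-[4-(methoxymethoxy)phenyl]chromane (C4 epimers) | CC(C)=CCC[C@H](C)/C=C/c1c(OCOC)cc2c(c1OCOC)C(OC)C[C@@H](c1ccc(OCOC)cc1)O2 | intermediate
17 | (2S)-6-[(1E,3S)-3,7-dimethylocta-1,6-dien-1-yl]-5,7-bis(methoxymethoxy)-2-[4-(methoxymethoxy)phenyl]chroman-4-ol (C4 epimers) | CC(C)=CCC[C@H](C)/C=C/c1c(OCOC)cc2c(c1OCOC)C(O)C[C@@H](c1ccc(OCOC)cc1)O2 | intermediate
18 | (2S)-6-[(1E,3S)-3,7-dimethylocta-1,6-dien-1-yl]-5,7-bis(methoxymethoxy)-2-[4-(methoxymethoxy)phenyl]chroman-4-one | CC(C)=CCC[C@H](C)/C=C/c1c(OCOC)cc2c(c1OCOC)C(=O)C[C@@H](c1ccc(OCOC)cc1)O2 | intermediate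
19 | (2S)-6-[(1E,3S)-3,7-dimethylocta-1,6-dien-1-yl]-5,7-dihydroxy-2-(4-hydroxyphenyl)chroman-4-one | CC(C)=CCC[C@H](C)/C=C/c1c(O)cc2c(c1O)C(=O)C[C@@H](c1ccc(O)cc1)O2 | target

**Step count**
Total steps: 13 (steps 1–2 make the styrene; steps 3–13 run from phloroglucinol to the target).
Longest linear sequence: 11 steps (steps 3–13).

**Steps most likely to fail**

Step 10 (bears the label "Proposed new method:"). Two processes may defeat it. Turnover may be lost to tight ion pairing or to Friedel–Crafts attack of the electron-rich ring A (C8–H) on the cation. Leakage between the two faces or between endo and exo approach would lower the configurational purity at C2. The fallback uses known chemistry, moves stereocontrol to a later resolution, sets out from 13 (with 3) and returns at 18. Aldehyde 13, trimethyl orthoformate and 3 are combined with Sc(OTf)3 (5 mol%) in CH2Cl2 at 0 °C, the established achiral three-component form of this chroman synthesis, in which acetal 14 forms in the flask. This should give the C2-epimeric 4-methoxyflavan F1. Hydrolysis and oxidation under the conditions of steps 11 and 12 then lead through the C2-epimeric flavan-4-ol F2 to the C2-epimeric flavanone F3. A Noyori–Ikariya asymmetric transfer hydrogenation run as a kinetic resolution (RuCl(p-cymene)[(R,R)-TsDPEN], HCO2H/Et3N, rt, stopped near half conversion) is expected to reduce the (2R) epimer to the cis alcohol (2R,4R)-flavan-4-ol F4. The (2S) ketone 18 is left behind and separated by chromatography.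

Step 9. The hydroxy acetal may ionise on concentration and oligomerise through its own methide, and the MOM ether next to the acetal carbon may be lost. The fallback masks the phenol during acetal formation, sets out from 13 and returns at 14. Silylation (t-BuMe2SiOTf, 2,6-lutidine, CH2Cl2, 0 °C) gives the silyl ether aldehyde F5, which cannot form a methide. Acetalisation as in step 9 gives the silyl ether dimethyl acetal F6, which can be purified on Et3N-deactivated silica. Bu4NF in THF at 0 °C with a pH 7 work-up then releases 14 under basic conditions directly before step 10.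

Step 6. The activated benzylic alcohol may ionise, and the cation may be captured by the trisubstituted alkene (cation–olefin cyclisation) or collapse to E/Z mixtures. The fallback avoids any cation, sets out from 9 and returns at 10. Oxidation (Dess–Martin periodinane, pyridine, CH2Cl2) gives the aryl ketone F7. KN(SiMe3)2 and PhNTf2 in THF at −78 °C convert its Z enolate into the (Z)-enol triflate F8. Formate reduction (Pd(OAc)2, PPh3, Bu3N, HCO2H, DMF, 60 °C) replaces the triflate by hydrogen with retention of geometry and should deliver the E alkene 10.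

**Further compounds**
F1 | step 10 | 6-[(1E,3S)-3,7-dimethylocta-1,6-dien-1-yl]-4-methoxy-5,7-bis(methoxymethoxy)-2-[4-(methoxymethoxy)phenyl]chromane, mixture of C2 epimers | CC(C)=CCC[C@H](C)/C=C/c1c(OCOC)cc2c(c1OCOC)C(OC)CC(c1ccc(OCOC)cc1)O2
F2 | step 10 | 6-[(1E,3S)-3,7-dimethylocta-1,6-dien-1-yl]-5,7-bis(methoxymethoxy)-2-[4-(methoxymethoxy)phenyl]chroman-4-ol, mixture of C2 epimers | CC(C)=CCC[C@H](C)/C=C/c1c(OCOC)cc2c(c1OCOC)C(O)CC(c1ccc(OCOC)cc1)O2
F3 | step 10 | 6-[(1E,3S)-3,7-dimethylocta-1,6-dien-1-yl]-5,7-bis(methoxymethoxy)-2-[4-(methoxymethoxy)phenyl]chroman-4-one, mixture of C2 epimers | CC(C)=CCC[C@H](C)/C=C/c1c(OCOC)cc2c(c1OCOC)C(=O)CC(c1ccc(OCOC)cc1)O2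
F4 | step 10 | (2R,4R)-6-[(1E,3S)-3,7-dimethylocta-1,6-dien-1-yl]-5,7-bis(methoxymethoxy)-2-[4-(methoxymethoxy)phenyl]chroman-4-ol | CC(C)=CCC[C@H](C)/C=C/c1c(OCOC)cc2c(c1OCOC)[C@H](O)C[C@H](c1ccc(OCOC)cc1)O2
F5 | step 9 | 6-(tert-butyldimethylsilyloxy)-3-[(1E,3S)-3,7-dimethylocta-1,6-dien-1-yl]-2,4-bis(methoxymethoxy)benzaldehyde | CC(C)=CCC[C@H](C)/C=C/c1c(OCOC)cc(O[Si](C)(C)C(C)(C)C)c(C=O)c1OCOC
F6 | step 9 | tert-butyl{2-(dimethoxymethyl)-4-[(1E,3S)-3,7-dimethylocta-1,6-dien-1-yl]-3,5-bis(methoxymethoxy)phenoxy}dimethylsilane | CC(C)=CCC[C@H](C)/C=C/c1c(OCOC)cc(O[Si](C)(C)C(C)(C)C)c(c1OCOC)C(OC)OC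
F7 | step 6 | (3S)-1-[2,6-bis(methoxymethoxy)-4-(triisopropylsilyloxy)phenyl]-3,7-dimethyloct-6-en-1-one | CC(C)=CCC[C@H](C)CC(=O)c1c(OCOC)cc(O[Si](C(C)C)(C(C)C)C(C)C)cc1OCOC
F8 | step 6 | (1Z,3S)-1-[2,6-bis(methoxymethoxy)-4-(triisopropylsilyloxy)phenyl]-3,7-dimethylocta-1,6-dien-1-yl trifluoromethanesulfonate | CC(C)=CCC[C@H](C)/C=C(\OS(=O)(=O)C(F)(F)F)c1c(OCOC)cc(O[Si](C(C)C)(C(C)C)C(C)C)cc1OCOC
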